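**Retrosynthetic overview**

1. Target 22 comes from its tris-silyl ether 21, and 21 from cis-alcohol 20. Ru transfer hydrogenation of isoflavone 18 with dynamic kinetic resolution sets C3, and Dess–Martin oxidation returns C4 to the ketone.
2. The isoflavone core (16) comes from a one-carbon ring expansion. The aryl(chloro)carbene carbon of diazirine 10 is inserted into the C2=C3 bond of 3,6-bis(silyloxy)benzofuran 12, so the five-membered furan ring (O1, C2, C3, C3a, C7a) becomes the six-membered pyran-4-one ring and the B ring arrives on the new C3.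
3. Enabling feature: C3 of the pyranone is a single carbon between the O–CH (C2) and the carbonyl carbon (C4) and carries the whole B ring. Removing it leaves a benzofuran-3-ol whose silyl enol ether C=C bond accepts a carbene, and the C4 oxygen together with the carbene's chloride opens the cyclopropane to a benzopyrylium.
4. B-ring piece 10 comes from pyrogallol acetonide 1 by para-bromination, O-prenylation, aromatic Claisen rearrangement (reverse prenyl group), O-methylation, aryllithium/carbodiimide amidination and Graham oxidation. A-ring piece 12 comes from 6-hydroxybenzofuran-3(2H)-one 11.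
5. Ring order: both benzene rings, the furan ring and the temporary dioxole ring are bought (1, 11). The pyranone ring is the only ring made (step 8, from the furan ring). The dioxole ring is opened in step 9.

Key step: step 8

Remark: the stereocentre as drawn is (S) (CIP order C4 > C2 > aryl > H); 1 and 11 are taken as purchasable.

**Route**

Step 1
Reactants: 1 2,2-dimethyl-1,3-benzodioxol-4-ol
Product: 2 7-bromo-2,2-dimethyl-1,3-benzodioxol-4-ol
Conditions: NBS (1.0 equiv), MeCN, −20 → 0 °C
Reagents that add atoms: N-bromosuccinimide, O=C1CCC(=O)N1Br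
Why: Electrophilic aromatic bromination of a phenol, in which C7 (para to the free hydroxyl, ortho to the tied-back ring oxygen, least hindered) should be the main site, installing both the para blocker for the Claisen step and the handle for the later carbon substituent.

Step 2
Reactants: 2 7-bromo-2,2-dimethyl-1,3-benzodioxol-4-ol
Product: 3 4-bromo-2,2-dimethyl-7-[(3-methylbut-2-en-1-yl)oxy]-1,3-benzodioxole
Conditions: prenyl bromide, K2CO3, DMF, rt
Reagents that add atoms: 1-bromo-3-methylbut-2-ene, CC(C)=CCBr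
Why: Williamson etherification of the phenoxide with a reactive allylic bromide, O-alkylation being favoured under carbonate conditions in a dipolar aprotic solvent.

Step 3
Reactants: 3 4-bromo-2,2-dimethyl-7-[(3-methylbut-2-en-1-yl)oxy]-1,3-benzodioxole
Product: 5 7-bromo-2,2-dimethyl-5-(2-methylbut-3-en-2-yl)-1,3-benzodioxol-4-ol, via ortho-dienone 4 (not isolated)
Conditions: PhNEt2, 190 °C (sealed tube), short reaction time
Reagents that add atoms: none
Why: Aromatic Claisen rearrangement, in which the [3,3] shift can only go to the one free ortho carbon and delivers the allyl unit inverted as the 1,1-dimethylallyl group in dienone 4, which tautomerises to the phenol, while the para bromine shuts off the onward Cope shift to the para position.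

Step 4
Reactants: 5 7-bromo-2,2-dimethyl-5-(2-methylbut-3-en-2-yl)-1,3-benzodioxol-4-ol
Product: 6 4-bromo-7-methoxy-2,2-dimethyl-6-(2-methylbut-3-en-2-yl)-1,3-benzodioxole
Conditions: MeI, K2CO3, DMF, 40 °C
Reagents that add atoms: iodomethane, CI
Why: Williamson O-methylation of the hindered but acidic phenol, which also removes the free hydroxyl beside the new alkene before it can cyclise onto it.

Step 5
Reactants: 6 4-bromo-7-methoxy-2,2-dimethyl-6-(2-methylbut-3-en-2-yl)-1,3-benzodioxole
Product: 9 7-methoxy-2,2-dimethyl-6-(2-methylbut-3-en-2-yl)-1,3-benzodioxole-4-carboximidamide hydrochloride, via aryllithium 7 (not isolated), via silylated lithium amidinate 8 (not isolated)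
Conditions: n-BuLi, THF, −78 °C; Me3SiN=C=NSiMe3, −78 °C → rt; HCl (4 M in dioxane), 0 °C
Reagents that add atoms: N,N′-bis(trimethylsilyl)carbodiimide, C[Si](C)(C)N=C=N[Si](C)(C)C; hydrogen chloride, Cl
Why: Bromine–lithium exchange gives aryllithium 7, whose addition to the carbodiimide carbon (the standard amidinate synthesis) gives 8, and anhydrous HCl strips both N-silyl groups to leave the amidinium chloride, the isolated vinyl group and the ketal being inert to these conditions.

Step 6
Reactants: 9 7-methoxy-2,2-dimethyl-6-(2-methylbut-3-en-2-yl)-1,3-benzodioxole-4-carboximidamide hydrochloride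
Product: 10 3-chloro-3-[7-methoxy-2,2-dimethyl-6-(2-methylbut-3-en-2-yl)-1,3-benzodioxol-4-yl]-3H-diazirine
Conditions: NaOCl (aq), LiCl, DMSO/pentane, 0 °C → rt, dark; used at once as a solution
Reagents that add atoms: sodium hypochlorite, [Na+].[O-]Cl; lithium chloride, [Li+].[Cl-] (exchangeable chloride pool, not consumed net)
Why: Graham oxidation of an amidine to a 3-aryl-3-chloro-3H-diazirine, where basic hypochlorite is a poor electrophile for the unactivated monosubstituted alkene and for the single ring C–H that is flanked by the amidinium and the tert-alkyl group.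

Step 7
Reactants: 11 6-hydroxy-1-benzofuran-3(2H)-one
Product: 12 3,6-bis[(tert-butyldimethylsilyl)oxy]-1-benzofuran
Conditions: TBSOTf (2.3 equiv), Et3N, CH2Cl2, 0 °C → rt
Reagents that add atoms: tert-butyldimethylsilyl trifluoromethanesulfonate, CC(C)(C)[Si](C)(C)OS(=O)(=O)C(F)(F)F
Why: Silylation of the phenol and soft enolisation/O-silylation of the ketone with silyl triflate and amine base, driven by formation of the aromatic furan ring.

Step 8
Reactants: 10 3-chloro-3-[7-methoxy-2,2-dimethyl-6-(2-methylbut-3-en-2-yl)-1,3-benzodioxol-4-yl]-3H-diazirine; 12 3,6-bis[(tert-butyldimethylsilyl)oxy]-1-benzofuran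
Product: 16 7-[(tert-butyldimethylsilyl)oxy]-3-[7-methoxy-2,2-dimethyl-6-(2-methylbut-3-en-2-yl)-1,3-benzodioxol-4-yl]-4H-chromen-4-one, via aryl(chloro)carbene 13 (not isolated), via chlorocyclopropane adduct 14 (not isolated), via 4-siloxybenzopyrylium chloride 15 (not isolated)
Conditions: 10 (1 equiv) added slowly to 12 (2.5 equiv), Na2CO3 (solid, acid scavenger), MeCN, 50 °C, dark
Reagents that add atoms: none
Why: Proposed new method: thermolysis of 10 releases N2 and the singlet carbene 13, which as an electrophilic carbene should add to the most electron-rich π bond present, the C2=C3 silyl enol ether bond of 12, to give chlorocyclopropane 14 by [2+1] cycloaddition; loss of chloride with 2π-electrocyclic opening of the shared C2–C3 bond, pushed by the ring oxygen and the 3-siloxy group and helped by the donor-substituted aryl group so that both C–Cl epimers can ionise, then gives the aromatic benzopyrylium 15, and chloride removes the silyl group from O4 to unveil the pyran-4-one. The closest known reaction types are the Ciamician–Dennstedt-type one-carbon ring expansions of indoles, pyrroles and indenes with halocarbenes (including carbenes from aryl chlorodiazirines) and the dihalocarbene ring expansion of cyclic silyl enol ethers to 2-halo-enones; the present pairing of an arylchlorocarbene with a benzofuran-3-ol silyl ether is not documented. The only ring formed is the pyranone, by ring expansion of the furan ring (cyclopropanation, then cyclopropyl-to-allyl cation opening), and its regiochemistry is fixed because the carbene carbon can only end up between C2 and the oxygen-bearing C3. No stereocentre survives the step, since 16 is planar, so the configuration of 14 is irrelevant. The step needs site selectivity for the enol ether over the vinyl group of the carbene's own aryl ring and over intramolecular trapping by the ortho oxygen; this is secured by the far higher nucleophilicity of the siloxy-substituted furan double bond (used in excess), by the hindered, meta-placed vinyl group, and by tying the ortho oxygen back in the dioxole ring so that it offers no reachable C–H bond or unstrained ylide.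

Step 9
Reactants: 16 7-[(tert-butyldimethylsilyl)oxy]-3-[7-methoxy-2,2-dimethyl-6-(2-methylbut-3-en-2-yl)-1,3-benzodioxol-4-yl]-4H-chromen-4-one
Product: 17 3-[2,3-dihydroxy-4-methoxy-5-(2-methylbut-3-en-2-yl)phenyl]-7-hydroxy-4H-chromen-4-one
Conditions: TFA/CH2Cl2/H2O (10:10:1), 0 °C → rt, under Ar
Reagents that add atoms: none
Why: Acid hydrolysis of the isopropylidene ketal and the aryl silyl ether on the achiral, acid-stable isoflavone, placed here so that no strong acid is needed once the stereocentre exists, the monosubstituted alkene having no neighbouring free phenol and protonating only slowly.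

Step 10
Reactants: 17 3-[2,3-dihydroxy-4-methoxy-5-(2-methylbut-3-en-2-yl)phenyl]-7-hydroxy-4H-chromen-4-one
Product: 18 3-[2,3-bis[(tert-butyldimethylsilyl)oxy]-4-methoxy-5-(2-methylbut-3-en-2-yl)phenyl]-7-[(tert-butyldimethylsilyl)oxy]-4H-chromen-4-one
Conditions: TBSCl (4 equiv), imidazole, DMF, rt
Reagents that add atoms: tert-butyldimethylsilyl chloride, CC(C)(C)[Si](C)(C)Cl
Why: Standard imidazole-promoted silylation of the three phenols gives fluoride-labile protection that tolerates the reduction and oxidation to come.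

Step 11
Reactants: 18 3-[2,3-bis[(tert-butyldimethylsilyl)oxy]-4-methoxy-5-(2-methylbut-3-en-2-yl)phenyl]-7-[(tert-butyldimethylsilyl)oxy]-4H-chromen-4-one
Product: 20 (3S,4S)-3-[2,3-bis[(tert-butyldimethylsilyl)oxy]-4-methoxy-5-(2-methylbut-3-en-2-yl)phenyl]-7-[(tert-butyldimethylsilyl)oxy]-3,4-dihydro-2H-chromen-4-ol, via racemic isoflavanone 19 (not isolated)
Conditions: RuCl[(S,S)-TsDPEN](p-cymene) (3 mol %), HCO2H/Et3N (5:2), EtOAc, 40 °C
Reagents that add atoms: none
Why: Noyori–Ikariya asymmetric transfer hydrogenation of an isoflavone, in which conjugate hydride transfer gives the rapidly enolising racemic ketone 19 and dynamic kinetic resolution in the carbonyl reduction gives the cis-alcohol, the (S,S)-catalyst being expected to set C4 as (S) as for chroman-4-one and the cis preference thereby setting C3 as (S), while the isolated alkene is untouched.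

Step 12
Reactants: 20 (3S,4S)-3-[2,3-bis[(tert-butyldimethylsilyl)oxy]-4-methoxy-5-(2-methylbut-3-en-2-yl)phenyl]-7-[(tert-butyldimethylsilyl)oxy]-3,4-dihydro-2H-chromen-4-ol
Product: 21 (3S)-3-[2,3-bis[(tert-butyldimethylsilyl)oxy]-4-methoxy-5-(2-methylbut-3-en-2-yl)phenyl]-7-[(tert-butyldimethylsilyl)oxy]-2,3-dihydro-4H-chromen-4-one
Conditions: Dess–Martin periodinane, CH2Cl2, 0 °C → rt
Reagents that add atoms: none
Why: Dess–Martin oxidation of the benzylic alcohol under base-free conditions removes the auxiliary C4 stereocentre and leaves C3 untouched because nothing present enolises the new ketone.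

Step 13
Reactants: 21 (3S)-3-[2,3-bis[(tert-butyldimethylsilyl)oxy]-4-methoxy-5-(2-methylbut-3-en-2-yl)phenyl]-7-[(tert-butyldimethylsilyl)oxy]-2,3-dihydro-4H-chromen-4-one
Product: 22 (3S)-3-[2,3-dihydroxy-4-methoxy-5-(2-methylbut-3-en-2-yl)phenyl]-7-hydroxy-2,3-dihydro-4H-chromen-4-one
Conditions: HF·pyridine, THF/pyridine, 0 °C → rt, under Ar
Reagents that add atoms: none
Why: Fluoride-mediated cleavage of the three aryl silyl ethers under buffered, weakly acidic conditions, in which the alkene is inert and the enolisable C3 centre should not epimerise.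

**Compound list**

1 | 2,2-dimethyl-1,3-benzodioxol-4-ol | CC1(C)Oc2cccc(O)c2O1 | starting material
2 | 7-bromo-2,2-dimethyl-1,3-benzodioxol-4-ol | CC1(C)Oc2c(Br)ccc(O)c2O1 | intermediate
3 | 4-bromo-2,2-dimethyl-7-[(3-methylbut-2-en-1-yl)oxy]-1,3-benzodioxole | CC(C)=CCOc1ccc(Br)c2OC(C)(C)Oc12 | intermediate
4 | 4-bromo-2,2-dimethyl-6-(2-methylbut-3-en-2-yl)-1,3-benzodioxol-7(6H)-one (ortho-dienone, racemic, not isolated) | C=CC(C)(C)C1C=C(Br)C2=C(OC(C)(C)O2)C1=O | intermediate
5 | 7-bromo-2,2-dimethyl-5-(2-methylbut-3-en-2-yl)-1,3-benzodioxol-4-ol | C=CC(C)(C)c1cc(Br)c2OC(C)(C)Oc2c1O | intermediate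
6 | 4-bromo-7-methoxy-2,2-dimethyl-6-(2-methylbut-3-en-2-yl)-1,3-benzodioxole | C=CC(C)(C)c1cc(Br)c2OC(C)(C)Oc2c1OC | intermediate
7 | [7-methoxy-2,2-dimethyl-6-(2-methylbut-3-en-2-yl)-1,3-benzodioxol-4-yl]lithium (not isolated) | [Li]c1cc(C(C)(C)C=C)c(OC)c2OC(C)(C)Oc12 | intermediate
8 | lithium N,N′-bis(trimethylsilyl)-7-methoxy-2,2-dimethyl-6-(2-methylbut-3-en-2-yl)-1,3-benzodioxole-4-carboximidamidate (not isolated) | C[Si](C)(C)N=C(N([Li])[Si](C)(C)C)c1cc(C(C)(C)C=C)c(OC)c2OC(C)(C)Oc12 | intermediate
9 | 7-methoxy-2,2-dimethyl-6-(2-methylbut-3-en-2-yl)-1,3-benzodioxole-4-carboximidamide hydrochloride | C=CC(C)(C)c1cc(C(N)=[NH2+])c2OC(C)(C)Oc2c1OC.[Cl-] | intermediate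
10 | 3-chloro-3-[7-methoxy-2,2-dimethyl-6-(2-methylbut-3-en-2-yl)-1,3-benzodioxol-4-yl]-3H-diazirine | C=CC(C)(C)c1cc(C2(Cl)N=N2)c3OC(C)(C)Oc3c1OC | intermediate
11 | 6-hydroxy-1-benzofuran-3(2H)-one | O=C1COc2cc(O)ccc12 | starting material
12 | 3,6-bis[(tert-butyldimethylsilyl)oxy]-1-benzofuran | CC(C)(C)[Si](C)(C)Oc1ccc2c(O[Si](C)(C)C(C)(C)C)coc2c1 | intermediate
13 | chloro[7-methoxy-2,2-dimethyl-6-(2-methylbut-3-en-2-yl)-1,3-benzodioxol-4-yl]carbene (not isolated) | Cl[C]c1cc(C(C)(C)C=C)c(OC)c2OC(C)(C)Oc12 | intermediate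
14 | 1-aryl-1-chloro-5,6b-bis[(tert-butyldimethylsilyl)oxy]-1a,6b-dihydro-1H-cyclopropa[b]benzofuran, aryl as in 10 (diastereomer mixture, racemic, not isolated) | CC(C)(C)[Si](C)(C)Oc1ccc2c(c1)OC1C(Cl)(c3cc(C(C)(C)C=C)c(OC)c4OC(C)(C)Oc34)C21O[Si](C)(C)C(C)(C)C | intermediate
15 | 4,7-bis[(tert-butyldimethylsilyl)oxy]-3-[7-methoxy-2,2-dimethyl-6-(2-methylbut-3-en-2-yl)-1,3-benzodioxol-4-yl]chromenylium chloride (not isolated) | CC(C)(C)[Si](C)(C)Oc1ccc2c(O[Si](C)(C)C(C)(C)C)c(-c3cc(C(C)(C)C=C)c(OC)c4OC(C)(C)Oc34)c[o+]c2c1.[Cl-] | intermediate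
16 | 7-[(tert-butyldimethylsilyl)oxy]-3-[7-methoxy-2,2-dimethyl-6-(2-methylbut-3-en-2-yl)-1,3-benzodioxol-4-yl]-4H-chromen-4-one | CC(C)(C)[Si](C)(C)Oc1ccc2c(c1)occ(-c3cc(C(C)(C)C=C)c(OC)c4OC(C)(C)Oc34)c2=O | intermediate
17 | 3-[2,3-dihydroxy-4-methoxy-5-(2-methylbut-3-en-2-yl)phenyl]-7-hydroxy-4H-chromen-4-one | C=CC(C)(C)c1cc(-c2coc3cc(O)ccc3c2=O)c(O)c(O)c1OC | intermediate
18 | 3-[2,3-bis[(tert-butyldimethylsilyl)oxy]-4-methoxy-5-(2-methylbut-3-en-2-yl)phenyl]-7-[(tert-butyldimethylsilyl)oxy]-4H-chromen-4-one | C=CC(C)(C)c1cc(-c2coc3cc(O[Si](C)(C)C(C)(C)C)ccc3c2=O)c(O[Si](C)(C)C(C)(C)C)c(O[Si](C)(C)C(C)(C)C)c1OC | intermediate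
19 | rac-3-[2,3-bis[(tert-butyldimethylsilyl)oxy]-4-methoxy-5-(2-methylbut-3-en-2-yl)phenyl]-7-[(tert-butyldimethylsilyl)oxy]-2,3-dihydro-4H-chromen-4-one (not isolated) | C=CC(C)(C)c1cc(C2COc3cc(O[Si](C)(C)C(C)(C)C)ccc3C2=O)c(O[Si](C)(C)C(C)(C)C)c(O[Si](C)(C)C(C)(C)C)c1OC | intermediate
20 | (3S,4S)-3-[2,3-bis[(tert-butyldimethylsilyl)oxy]-4-methoxy-5-(2-methylbut-3-en-2-yl)phenyl]-7-[(tert-butyldimethylsilyl)oxy]-3,4-dihydro-2H-chromen-4-ol | C=CC(C)(C)c1cc([C@H]2COc3cc(O[Si](C)(C)C(C)(C)C)ccc3[C@H]2O)c(O[Si](C)(C)C(C)(C)C)c(O[Si](C)(C)C(C)(C)C)c1OC | intermediate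
21 | (3S)-3-[2,3-bis[(tert-butyldimethylsilyl)oxy]-4-methoxy-5-(2-methylbut-3-en-2-yl)phenyl]-7-[(tert-butyldimethylsilyl)oxy]-2,3-dihydro-4H-chromen-4-one | C=CC(C)(C)c1cc([C@H]2COc3cc(O[Si](C)(C)C(C)(C)C)ccc3C2=O)c(O[Si](C)(C)C(C)(C)C)c(O[Si](C)(C)C(C)(C)C)c1OC | intermediate
22 | (3S)-3-[2,3-dihydroxy-4-methoxy-5-(2-methylbut-3-en-2-yl)phenyl]-7-hydroxy-2,3-dihydro-4H-chromen-4-one | C=CC(C)(C)c1cc([C@H]2COc3cc(O)ccc3C2=O)c(O)c(O)c1OC | target

**Step count**

Total steps: 13. Longest linear sequence: 12 (steps 1–6 and 8–13; step 7 is the one-step side branch).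

**Steps most likely to fail**

1. Step 8 (proposed new method). The carbene may be lost to azine formation with unreacted diazirine or to intramolecular trapping before it meets the enol ether, or the cyclopropane epimer with chlorine on the convex face may fail to ionise. The fallback uses known chemistry, keeps the furan-to-pyranone ring expansion, sets out from 12 and 6 and comes back at 16. Dibromocarbene ring expansion of 12 (CHBr3, KOt-Bu, hexane, −20 °C → rt; the classical dihalocarbene route from a cyclic silyl enol ether to the ring-enlarged 2-bromo-enone with loss of the silyl group) should give 3-bromo-7-[(tert-butyldimethylsilyl)oxy]-4H-chromen-4-one F1. Miyaura borylation of 6 (B2pin2, Pd(dppf)Cl2, KOAc, dioxane, 90 °C) should give 2-[7-methoxy-2,2-dimethyl-6-(2-methylbut-3-en-2-yl)-1,3-benzodioxol-4-yl]-4,4,5,5-tetramethyl-1,3,2-dioxaborolane F2. Suzuki–Miyaura coupling of the two (Pd(OAc)2, SPhos, anhydrous K3PO4, toluene, 80 °C) should then give 16.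

2. Step 3. Thermal loss of the prenyl group (return to the phenol) or further reaction of the product phenol with its new alkene (abnormal Claisen rearrangement, cyclisation) may outpace clean rearrangement. The fallback builds the quaternary benzylic carbon by allylic substitution instead of a sigmatropic shift, sets out from 1 and comes back at 6. Amine-catalysed ortho-bromination of 1 (NBS, cat. i-Pr2NH, CH2Cl2, 0 °C) should give 5-bromo-2,2-dimethyl-1,3-benzodioxol-4-ol F3. O-Methylation (MeI, K2CO3, DMF) should give 5-bromo-4-methoxy-2,2-dimethyl-1,3-benzodioxole F4. Magnesium insertion (Mg, LiCl, THF) should give bromo(4-methoxy-2,2-dimethyl-1,3-benzodioxol-5-yl)magnesium F5. In the presence of CuBr·SMe2 this should undergo anti-SN2′ substitution of 3-methylbut-2-en-1-yl pyridine-2-carboxylate (THF, −40 → 0 °C) to give 4-methoxy-2,2-dimethyl-5-(2-methylbut-3-en-2-yl)-1,3-benzodioxole F6. Bromination with NBS in MeCN at the only open activated position (para to the methoxy group) should then give 6.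

3. Step 11. The carbonyl reduction may be slow, or the dynamic kinetic resolution may give poor cis- or enantioselectivity because of the crowded ortho-silyloxy B ring; aryl silyl ethers may also erode in the formate buffer. The fallback replaces reduction and re-oxidation by an enantioselective protonation, sets out from 18 and comes back at 21. Conjugate reduction of 18 with L-Selectride (THF, −78 °C) should give lithium 3-[2,3-bis[(tert-butyldimethylsilyl)oxy]-4-methoxy-5-(2-methylbut-3-en-2-yl)phenyl]-7-[(tert-butyldimethylsilyl)oxy]-2H-chromen-4-olate F7. O-Acylation in the same flask with allyl chloroformate should give allyl 3-[2,3-bis[(tert-butyldimethylsilyl)oxy]-4-methoxy-5-(2-methylbut-3-en-2-yl)phenyl]-7-[(tert-butyldimethylsilyl)oxy]-2H-chromen-4-yl carbonate F8. Palladium-catalysed decarboxylative asymmetric protonation (Pd2(dba)3, a t-Bu-PHOX-type ligand whose enantiomer is chosen to deliver the (S)-ketone, Meldrum's acid as proton donor, dioxane, 40 °C) should give 21 directly.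

**Further compounds**

F1 | step 8 | 3-bromo-7-[(tert-butyldimethylsilyl)oxy]-4H-chromen-4-one | CC(C)(C)[Si](C)(C)Oc1ccc2c(c1)occ(Br)c2=O
F2 | step 8 | 2-[7-methoxy-2,2-dimethyl-6-(2-methylbut-3-en-2-yl)-1,3-benzodioxol-4-yl]-4,4,5,5-tetramethyl-1,3,2-dioxaborolane | C=CC(C)(C)c1cc(B2OC(C)(C)C(C)(C)O2)c3OC(C)(C)Oc3c1OC
F3 | step 3 | 5-bromo-2,2-dimethyl-1,3-benzodioxol-4-ol | CC1(C)Oc2ccc(Br)c(O)c2O1
F4 | step 3 | 5-bromo-4-methoxy-2,2-dimethyl-1,3-benzodioxole | COc1c(Br)ccc2OC(C)(C)Oc12
F5 | step 3 | bromo(4-methoxy-2,2-dimethyl-1,3-benzodioxol-5-yl)magnesium | COc1c([Mg]Br)ccc2OC(C)(C)Oc12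
F6 | step 3 | 4-methoxy-2,2-dimethyl-5-(2-methylbut-3-en-2-yl)-1,3-benzodioxole | C=CC(C)(C)c1ccc2OC(C)(C)Oc2c1OC
F7 | step 11 | lithium 3-[2,3-bis[(tert-butyldimethylsilyl)oxy]-4-methoxy-5-(2-methylbut-3-en-2-yl)phenyl]-7-[(tert-butyldimethylsilyl)oxy]-2H-chromen-4-olate | [Li]OC1=C(c2cc(C(C)(C)C=C)c(OC)c(O[Si](C)(C)C(C)(C)C)c2O[Si](C)(C)C(C)(C)C)COc2cc(O[Si](C)(C)C(C)(C)C)ccc12
F8 | step 11 | allyl 3-[2,3-bis[(tert-butyldimethylsilyl)oxy]-4-methoxy-5-(2-methylbut-3-en-2-yl)phenyl]-7-[(tert-butyldimethylsilyl)oxy]-2H-chromen-4-yl carbonate | C=CCOC(=O)OC1=C(c2cc(C(C)(C)C=C)c(OC)c(O[Si](C)(C)C(C)(C)C)c2O[Si](C)(C)C(C)(C)C)COc2cc(O[Si](C)(C)C(C)(C)C)ccc12
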